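Start with D. You asked for a quick number on L, but L stands at the far end of a chain, so I first read how much G it takes to move D.

in all of them: D 0.50 M (in portions, 3)
- Thursday's: G 0.54 M; run made earlier; portions every 30 h
- Tuesday's: G 1.3 M; run made earlier; portions every 30 h
- Friday's: G 1.9 M; run made earlier; portions every 30 h
- cedar: G 0.750 M; the portions of D follow each other after 30 h, the first at the start; time 4.0 d
- oak: G 1.50 M; the portions of D follow each other after 30 h, the first at the start; time 4.0 d
- alder: G 2.00 M; the portions of D follow each other after 30 h, the first at the start; time 4.0 d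

| run | time / h | L / % | Z / % | D / % |
|---|---|---|---|---|
| Thursday's | 10.0 | 0 | 5 | 27 |
| Thursday's | 20.0 | 0 | 7 | 22 |
| Thursday's | 30.0 | 0 | 6 | 21 |
| Thursday's | 40.0 | 0 | 13 | 43 |
| Thursday's | 50.0 | 4 | 15 | 38 |
| Tuesday's | 4.00 | 0 | 5 | 25 |
| Tuesday's | 12.0 | 1 | 12 | 18 |
| Tuesday's | 20.0 | 1 | 10 | 12 |
| Tuesday's | 30.0 | 0 | 11 | 9 |
| Tuesday's | 50.0 | 5 | 18 | 19 |
| Friday's | 10.0 | 0 | 12 | 14 |
| Friday's | 20.0 | 1 | 12 | 8 |
| Friday's | 30.0 | 3 | 10 | 4 |
| Friday's | 40.0 | 9 | 20 | 20 |
| Friday's | 50.0 | 12 | 21 | 10 |

(each reading ± 1.5 percentage points)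



* L at the end, in percent of the D charged, for each flask in turn (cedar, oak, alder)

Take the first portion, which has the flask to itself until the second arrives. In Friday's run it is down to 12.0 % of itself after 30 h, or 0.921 powers of ten, and with G at 1.9 M above that portion's share, the decay is pseudo-first-order. In Tuesday's run it is down to 27.0 %, or 0.569 powers of ten. So I carry one quantity, the decade dose, meaning G concentration times time for a tenfold fall of D: 65.2 M·h. It is a reading with a scatter of 1.5 percentage points behind it, taken with G as charged.

Now cedar. Its first portion gets 1.10 powers of ten by the end, and alder's last portion gets the same dose, 1.10. Friday's first portion, at 0.921 powers, had given L 3 % of the charge. But these doses take G as charged, and G is consumed along the way, while that reading covers one portion and the asked L counts the whole charge. So I commit to no figure of my own for L in cedar, oak or alder.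

The forecast gives 6 %, 24 % and 37 %, on a chain with “each step first order in G”.

The flask gives 4.85 %, 19.2 % and 29.5 %, each below the forecast.

    D + G → Z (k = 0.0390 M⁻¹ h⁻¹)
    G + J → L (k = 0.0360 M⁻¹ h⁻¹)
    G + Z → J (k = 0.0150 M⁻¹ h⁻¹)
    Z ⇌ Q (K = 0.440, k = 0.0220 h⁻¹)
    Z → X (k = 0.0170 h⁻¹)

Alder at the end holds 28.3 % as X beside 29.5 % as L. Now use the decade dose again, with G averaged between its charge and what is left at the end. The portions then leave 31.5 % of the charge as D in cedar, where the flask has 32.9 %, and 5.36 % in alder, where it has 6.10 %.

The readings stem from a simulated flask on assumed constants.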